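**Retrosynthetic overview**
- The pyrazinone ring is closed last, at N1–C2: an oxime nitrogen acylates on an alanine methyl ester, and tautomerisation gives the aromatic cyclic hydroxamic acid.
- That oxime comes from a nitro group, so the nitro nitrogen ends up as N1–OH and the nitro-bearing carbon as C6.
- Key C–C bond, C6–CH2: the nitro-stabilised carbon of a nitroketene N,O-acetal (an acyl-anion equivalent for C6) is joined to a formaldehyde-derived CH2 and to indole C3 in one three-component step.
- The nitroketene N,O-acetal already carries C5–OMe, N4, C3–Me and C2; it comes from 1,1-bis(methylsulfanyl)-2-nitroethene, NaOMe and methyl L-alaninate.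
- 7-Prenylindole comes from 7-bromoindole by Stille prenylation; the indole ring is bought and the pyrazinone ring is the only ring formed.

Assumption: the target SMILES has no stereocentre, so the compound is achiral and needs no enantiocontrol; the L-alanine centre carried through 7–10 is erased in the last step.

**Route**

Step 1
Reactants: 1 7-bromo-1H-indole; 2 tributyl(3-methylbut-2-en-1-yl)stannane
Product: 3 7-(3-methylbut-2-en-1-yl)-1H-indole
Conditions: Pd(PPh3)4 (5 mol %), DMF, 100 °C
Reagents that add atoms: none
Why: Migita–Kosugi–Stille coupling, in which zerovalent palladium inserts into the C7–Br bond, the allylstannane transmetalates and reductive elimination at the unhindered allyl terminus gives the linear prenyl arene with the free indole N–H tolerated; no stereocentre is formed.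

Step 2
Reactants: 4 1,1-bis(methylsulfanyl)-2-nitroethene; 5 methyl L-alaninate hydrochloride
Product: 7 methyl N-[(E)-1-methoxy-2-nitroethenyl]-L-alaninate, via 1,1-dimethoxy-2-nitroethene 6 (not isolated)
Conditions: NaOMe (2.0 equiv), MeOH, 0 °C to rt; then 5 (1.0 equiv), AcOH (1.0 equiv), N2 sparge, rt
Reagents that add atoms: sodium methoxide, C[O-].[Na+]
Why: Vinylic addition–elimination on a push–pull nitroalkene, in which methoxide replaces both MeS groups because thiolate is the better leaving group from the nitronate adduct, and the amino ester then replaces one MeO and stops there because the N,O-acetal is deactivated by the nitrogen lone pair and its N–H···O2N hydrogen bond; no new stereocentre is formed and the (S)-centre of 5 is only carried along.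

Step 3
Reactants: 3 7-(3-methylbut-2-en-1-yl)-1H-indole; 7 methyl N-[(E)-1-methoxy-2-nitroethenyl]-L-alaninate
Product: 9 methyl N-[(1E)-1-methoxy-3-[7-(3-methylbut-2-en-1-yl)-1H-indol-3-yl]-2-nitroprop-1-en-1-yl]-L-alaninate, via nitroazadiene 8 (not isolated)
Conditions: (CH2O)n (1.3 equiv), L-proline (10 mol %), MeCN, 40 °C
Reagents that add atoms: formaldehyde (used as paraformaldehyde), C=O
Why: Proposed new method: the nitro-bearing carbon of push–pull nitroenamine 7 is a nitronate-type carbanion that serves as an acyl-anion equivalent for C6 (it ends at the oxime oxidation level) and condenses with formaldehyde under proline catalysis (Henry/Knoevenagel) to the 2-nitro-1-azadiene 8, whose CH2 terminus is captured by indole C3 in a Friedel–Crafts Michael addition, so the C6–CH2 bond joins two carbons that are both electrophilic in their normal polarity; the closest known reaction type is the Yonemitsu three-component condensation of indole, an aldehyde and Meldrum's acid, together with the gramine alkylation of nitroacetates; no stereocentre is set and the alkene geometry is held only by the N–H···O2N hydrogen bond.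

Step 4
Reactants: 9 methyl N-[(1E)-1-methoxy-3-[7-(3-methylbut-2-en-1-yl)-1H-indol-3-yl]-2-nitroprop-1-en-1-yl]-L-alaninate
Product: 11 astepyrazinoxide, via oxime imidate 10 (not isolated)
Conditions: SnCl2 (1.5 equiv), PhSH (6 equiv), Et3N (6 equiv), MeCN, rt, degassed; then DBU (2 equiv), MeOH, 50 °C; aq. citric acid work-up
Reagents that add atoms: none
Why: The tin thiolate reagent [Et3NH][Sn(SPh)3] (divalent tin) deoxygenates aliphatic nitro groups to oximes under basic conditions that spare the prenyl alkene, the indole and the imidate, and the oxime nitrogen of 10 then acylates on the methyl ester (6-exo-trig, the ring closure used for 1-hydroxy-2-pyridones from oxo ester oximes), after which the N-acyl nitrone tautomerises by C3–H shift to the aromatic cyclic hydroxamic acid, which erases the alanine stereocentre and gives the achiral target.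

**Compound list**

1 | 7-bromo-1H-indole | Brc1cccc2cc[nH]c12 | starting material
2 | tributyl(3-methylbut-2-en-1-yl)stannane | CCCC[Sn](CCCC)(CCCC)CC=C(C)C | starting material
3 | 7-(3-methylbut-2-en-1-yl)-1H-indole (7-prenylindole) | CC(C)=CCc1cccc2cc[nH]c12 | intermediate
4 | 1,1-bis(methylsulfanyl)-2-nitroethene | CSC(SC)=C[N+](=O)[O-] | starting material
5 | methyl L-alaninate hydrochloride | C[C@H](N)C(=O)OC.Cl | starting material
6 | 1,1-dimethoxy-2-nitroethene | COC(OC)=C[N+](=O)[O-] | intermediate
7 | methyl N-[(E)-1-methoxy-2-nitroethenyl]-L-alaninate (N–H cis to NO2) | CO/C(N[C@@H](C)C(=O)OC)=C/[N+](=O)[O-] | intermediate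
8 | methyl N-(1-methoxy-2-nitroprop-2-en-1-ylidene)-L-alaninate (C=N geometry not fixed) | C=C([N+](=O)[O-])C(OC)=N[C@@H](C)C(=O)OC | intermediate
9 | methyl N-[(1E)-1-methoxy-3-[7-(3-methylbut-2-en-1-yl)-1H-indol-3-yl]-2-nitroprop-1-en-1-yl]-L-alaninate (N–H cis to NO2; in equilibrium with its 2-nitro imidate tautomer) | CO/C(N[C@@H](C)C(=O)OC)=C(\Cc1c[nH]c2c(CC=C(C)C)cccc12)[N+](=O)[O-] | intermediate
10 | methyl N-[2-(hydroxyimino)-1-methoxy-3-[7-(3-methylbut-2-en-1-yl)-1H-indol-3-yl]propylidene]-L-alaninate (E/Z mixture at both C=N bonds) | COC(=N[C@@H](C)C(=O)OC)C(=NO)Cc1c[nH]c2c(CC=C(C)C)cccc12 | intermediate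
11 | astepyrazinoxide, 1-hydroxy-5-methoxy-3-methyl-6-{[7-(3-methylbut-2-en-1-yl)-1H-indol-3-yl]methyl}pyrazin-2(1H)-one (achiral) | COc1nc(C)c(=O)n(O)c1Cc1c[nH]c2c(CC=C(C)C)cccc12 | target

**Step count**
Total: 4 steps. Longest linear sequence: 3 steps (1 → 3 → 9 → 11; step 2 is a one-step side branch from 4 and 5).

**Three steps most likely to fail, with fallbacks**

Step 3 (three-component coupling). The risks are bis(indolyl)methane formation and methylene-bridged dimers of 7. The fallback sets out from 3 and comes back at 9. Compound 3 is aminomethylated at C3 with dimethyl(methylidene)ammonium iodide in MeCN to give 7-prenylgramine F1. MeI in THF converts it into the quaternary methiodide F2. F2 and 7 with K2CO3 in MeCN at rt give 9: trimethylamine is eliminated to the 3-methyleneindolenine, which is captured by the nitro-stabilised anion of 7, as in the classical gramine route to tryptophans. The electrophile is preformed, and neither free formaldehyde nor a secondary amine that could displace the methoxy group is present.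

Step 4 (deoxygenation to the oxime and ring closure). The risks are reduction that does not stop at the oxime, slow acylation of the oxime nitrogen, and binding of tin by the hydroxamic acid product. The fallback sets out from 9 and comes back at 11. Zn dust and NH4Cl in aqueous THF–MeOH at 0 °C take the nitro group to the acyclic hydroxylamine F3. Its nitrogen is a much better nucleophile than an oxime nitrogen and lactamises on the ester to the 1-hydroxy-3,6-dihydropyrazin-2(1H)-one F4. Activated MnO2 in CH2Cl2 at rt dehydrogenates F4 to the aromatic 11.

Step 2 (nitroketene N,O-acetal). The risks are incomplete or reversible MeS/MeO exchange and moisture sensitivity of 6. The fallback sets out from 5 and comes back at 7. Commercial chloroacetonitrile with catalytic NaOMe in MeOH gives methyl 2-chloroethanimidate F5. F5 exchanges its NH with the amino ester salt 5 to give methyl N-(2-chloro-1-methoxyethylidene)-L-alaninate F6. Kornblum displacement of chloride with NaNO2 (phloroglucinol, DMF, rt) gives the nitro imidate, which is the tautomer of 7.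

**Further compounds**

F1 | step 3 | N,N-dimethyl-1-[7-(3-methylbut-2-en-1-yl)-1H-indol-3-yl]methanamine (7-prenylgramine) | CN(C)Cc1c[nH]c2c(CC=C(C)C)cccc12
F2 | step 3 | N,N,N-trimethyl-1-[7-(3-methylbut-2-en-1-yl)-1H-indol-3-yl]methanaminium iodide | C[N+](C)(C)Cc1c[nH]c2c(CC=C(C)C)cccc12.[I-]
F3 | step 4 | methyl N-[2-(hydroxyamino)-1-methoxy-3-[7-(3-methylbut-2-en-1-yl)-1H-indol-3-yl]propylidene]-L-alaninate (mixture of epimers at the hydroxyamino carbon) | COC(=N[C@@H](C)C(=O)OC)C(NO)Cc1c[nH]c2c(CC=C(C)C)cccc12
F4 | step 4 | (3S)-1-hydroxy-5-methoxy-3-methyl-6-{[7-(3-methylbut-2-en-1-yl)-1H-indol-3-yl]methyl}-3,6-dihydropyrazin-2(1H)-one (mixture of epimers at C6) | COC1=N[C@@H](C)C(=O)N(O)C1Cc1c[nH]c2c(CC=C(C)C)cccc12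
F5 | step 2 | methyl 2-chloroethanimidate | COC(=N)CCl
F6 | step 2 | methyl N-(2-chloro-1-methoxyethylidene)-L-alaninate | COC(CCl)=N[C@@H](C)C(=O)OC
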